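## Analysis of the target

Compound 16 is an isoflavan quinone. A 6,7,8-trimethoxychroman (benzene ring A fused to the dihydropyran ring C made of O1, C2, C3, C4, C4a and C8a) carries at C3 a fully substituted 1,4-benzoquinone, ring B, with C1' bonded to C3, carbonyl groups at C3' and C6' and methoxy groups at C2', C4' and C5'. The only stereocentre is C3 (S), a tertiary C–H between C2 (OCH2), C4 (benzylic CH2) and C1'; it has no neighbouring stereocentre or heteroatom, so it cannot be set by relay. The quinone is the sensitive group: it is electrophilic and easily reduced, and because H3 is allylic to C1'=C2', base can tautomerise it to a quinone methide and racemise C3. Ring A, with O1 and the 6-methoxy group para to each other, is itself an oxidisable arene. The synthesis is hard because the crowded C3–C1' bond must be made with absolute control at an isolated centre, and because the quinone must be unveiled last by an oxidant that tells ring B from ring A. The strategy rests on three facts: C1' is the only ring B carbon with a carbon substituent, its neighbour C6' carries oxygen, and C4 is a benzylic carbon whose cation is stabilised by O1 (ortho to C4a) and the 7-methoxy group (para to C4a). A temporary C4–O6' bond therefore turns the target into the cis-fused pterocarpan 14, and since O6' is para to the C3' oxygen, the quinone is the oxidised form of the 6'-hydroxy-3'-methoxy arene 15.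

## Retrosynthetic reasoning

16 to 15. No skeletal bond is cut. The quinone is traced back to the para-methoxyphenol 15, in which C6' carries the only free hydroxyl group of the molecule. This places the sensitive quinone in the last step and gives the oxidant a handle on ring B that ring A lacks. The forward reaction has to oxidise the phenol and exchange the C3' methoxy group for a carbonyl oxygen without touching ring A or C3.

15 to 14. The C4–O6' bond is reconnected, which gives the cis-pterocarpan 14. The isolated centre C3 becomes C6a, one of two adjacent centres in a rigid fused system that an annulation can build. The forward reaction has to break only the benzylic C11a–O11 bond by hydrogenolysis; C11a is erased and C6a is kept.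

14 to 7 and 13. The bonds C6a–C6b (C3–C1') and C11a–O11 (C4–O6') are cut together. These are the two bonds that a polarised alkene forms with a three-atom C–C–O unit of a phenoxonium ion. Chromene 7 is nucleophilic at C3 and gives a stabilised cation at C4; quinone monoketal 13 has a single C–H carbon (C6), next to the carbonyl oxygen that closes the ring. The cut is made here because it is the most convergent one, both rings arrive fully oxygenated, and the stereocentre is created in the same event as the hindered C–C bond. The forward reaction has to ionise 13 with a chiral acid, form the C–C bond at C6 of 13, close the dihydrofuran cis, and take its facial selectivity from the chiral counter-anion.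

13 to 12, 10 and 8. The ketal carbon of 13 is the para carbon of phenol 12, so 13 follows from 12 by oxidative dearomatisation in an alcohol that supplies the second methoxy group. Phenol 12 comes from aldehyde 10 by exchange of the formyl group for oxygen (Dakin oxidation). The aryl–CHO bond of 10 is cut back to arene 8; the two free positions of 8 are equivalent, so the formylation has no regiochemical question.

7 to 5, then to 3 and 4. The C4–C4a bond of the chromene is cut, which gives aryl propargyl ether 5 (propargyl Claisen rearrangement in the forward sense). The ether O–CH2 bond is then cut to phenol 3 and propargyl bromide 4. Phenol 3 has one free ortho position only, so the ring can close in one direction only.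

8 and 5 to 3, then to 1. Arene 8 is the methyl ether of phenol 3, so both halves of the molecule converge on 3. Phenol 3 comes from the commercial aldehyde 1 by a second formyl-to-oxygen exchange.

## Alternatives that were turned down

Alternative 1: Ring A is not bought but built from a four-carbon unit. The ring A bonds around C4a–C8a are traced back to dimethyl squarate A1, which is alkynylated to the 4-alkynyl-4-hydroxycyclobutenone A2; A2 already holds the C3 stereocentre and a pentamethoxyphenyl precursor of ring B in its side chain. In the forward key step (Moore rearrangement), thermolysis opens A2 to an enynylketene, the ketene carbon (later C8a) bonds to the distal alkyne carbon (later C4a), and hydrogen transfer in the diradical gives quinone A3.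
- For: the reaction type is known, the 2,3-dimethoxy-5-alkylquinone is assembled without regiochemical doubt, and the stereocentre would come from established auxiliary or catalytic alkylation chemistry and is not endangered by the thermolysis. On certainty of stereocontrol this alternative is stronger than the chosen route.
- Against: A3 has the oxidation states of the two rings inverted relative to 16. Ring A is a quinone that must be reduced, cyclised onto C2 after desilylation and methylated. Ring B is a pentamethoxyarene that must then be oxidised in the presence of the equally electron-rich ring A, with no free phenol to direct the oxidant. The thermolysis can also divert to alkylidenecyclopentenediones, and the chiral side chain needs its own multi-step synthesis, so the count is well above that of the chosen route.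
- Comparison: the chosen route offers both rings from one cheap aldehyde, the C3–C1' bond and the stereocentre in one step, and a chemoselective last oxidation, because 15 carries a single phenol on ring B.

Alternative 2: The O1–C8a bond is cut, and the chroman is derived from the carbocyclic cis-indanol A4 by insertion of oxygen between the aromatic carbon and the carbinol carbon. In the forward key step (Hock rearrangement), acidic peroxide converts A4 into its benzylic hydroperoxide, the ring A carbon migrates from carbon to oxygen, and water adds to the cyclic oxocarbenium ion to give lactol A5. Reduction of the lactol carbon to CH2 and oxidation of ring B would follow.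
- For: the two centres of A4 can be set by asymmetric transfer hydrogenation under dynamic kinetic resolution, a known and reliable process, and the migrating aryl carbon has ortho and para methoxy groups, which is ideal for migration. Here too the enantiocontrol rests on precedent, which the chosen route cannot claim.
- Against: in A5 the C3 centre is α to a masked aldehyde and passes through an oxocarbenium ion that can lose H3, so acid-mediated epimerisation is built into the key step. Strongly acidic peroxide on two very electron-rich arenes invites ring oxidation. The lactol needs an extra reduction, A4 is itself long to make, and the final ring B oxidation has the same selectivity problem as in alternative 1.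
- Comparison: the chosen route makes the O1–C8a bond from a phenol at the outset, never places C3 next to a carbonyl-level carbon, and is shorter.

Alternative 3: Ring B is built last. The bonds C6'–C1', C2'–C3' and C5'–C6' are cut, which gives 2,3,4-trimethoxycyclobutenone A6 and the chromanyl siloxyalkyne A7. In the forward key step (Danheiser benzannulation), heating opens A6 to a vinylketene that adds across A7, with the ketene carbon going to the alkyne carbon that bears the chromanyl group; the resulting 2-vinylcyclobutenone opens to a dienylketene, which electrocyclises to phenol A8.
- For: the polarity of the ynol ether dictates the regiochemistry of the hexasubstituted ring. The oxygens arrive differentiated (free 6'-OH para to the 3'-methoxy group, silyl ether at C2'), so para-quinone formation is unambiguous, and no new enantioselective reaction is needed. On these points it is at least as strong as the chosen route.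
- Against: the stereocentre of A7 must come from a separate asymmetric hydrogenation and then survive a strongly basic ester-to-ynolate homologation while it is α to the carbonyl group. A6 is not commercial. A benzannulation that places a secondary alkyl group between two oxygenated carbons of a fully substituted benzene is the sterically worst case. After A8, oxidation, desilylation and O-methylation of a hydroxyquinone are still required.
- Comparison: the chosen route needs two easily made partners and two steps after the annulation, at the price of an unproven enantioselective step, for which a known fallback exists.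

Key step: step 8

Assumption: the sense of induction of the chiral acid in step 8 cannot be derived from structure alone. The catalyst enantiomer is not assigned in advance, and the first assay shows which is the one leading to (6aS,11aS)-14.

## Route

Step 1
Reactants: 1 2,3,4-trimethoxybenzaldehyde
Product: 3 2,3,4-trimethoxyphenol, via 2,3,4-trimethoxyphenyl formate 2 (not isolated)
Conditions: 30% aq. H2O2, H2SO4 (cat.), MeOH, rt
Reagents that add atoms: hydrogen peroxide OO
Why: Acid-catalysed Dakin oxidation (Baeyer–Villiger type): the peroxide adds to the aldehyde, the electron-rich aryl group (ortho and para methoxy) migrates to oxygen to give formate 2, and acid-catalysed methanolysis of 2 releases phenol 3; the aryl methyl ethers are inert.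

Step 2
Reactants: 3 2,3,4-trimethoxyphenol; 4 propargyl bromide
Product: 5 1,2,3-trimethoxy-4-(prop-2-yn-1-yloxy)benzene
Conditions: K2CO3, acetone, reflux
Reagents that add atoms: none
Why: Williamson ether synthesis; the phenoxide of 3 displaces bromide from the primary propargylic halide by SN2.

Step 3
Reactants: 5 1,2,3-trimethoxy-4-(prop-2-yn-1-yloxy)benzene
Product: 7 6,7,8-trimethoxy-2H-chromene, via 6-(propa-1,2-dienyl)-2,3,4-trimethoxyphenol 6 (not isolated)
Conditions: PhNEt2, 210 °C, Ar
Reagents that add atoms: none
Why: Aryl propargyl ether Claisen rearrangement; the [3,3]-shift can deliver the allene only to C6 because C2 carries a methoxy group, enolisation gives allenylphenol 6, and a 1,5-hydrogen shift followed by oxa-6π-electrocyclisation closes the pyran ring of 7.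

Step 4
Reactants: 3 2,3,4-trimethoxyphenol
Product: 8 1,2,3,4-tetramethoxybenzene
Conditions: MeI, K2CO3, acetone, reflux
Reagents that add atoms: iodomethane CI
Why: O-Methylation of the phenoxide (Williamson ether synthesis); the two free ring positions of 8 are equivalent, which removes any regiochemical question from step 5.

Step 5
Reactants: 8 1,2,3,4-tetramethoxybenzene
Product: 10 2,3,4,5-tetramethoxybenzaldehyde, via N,N-dimethyl-2,3,4,5-tetramethoxybenzylideneiminium chloride 9 (not isolated)
Conditions: POCl3, DMF, 0 to 80 °C; then H2O, 50 °C
Reagents that add atoms: N,N-dimethylformamide CN(C)C=O; water O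
Why: Vilsmeier–Haack formylation; the chloroiminium ion attacks the free position, which is ortho to one methoxy group and para to another, and iminium salt 9 is hydrolysed on work-up to the aldehyde.

Step 6
Reactants: 10 2,3,4,5-tetramethoxybenzaldehyde
Product: 12 2,3,4,5-tetramethoxyphenol, via 2,3,4,5-tetramethoxyphenyl formate 11 (not isolated)
Conditions: 30% aq. H2O2, H2SO4 (cat.), MeOH, rt
Reagents that add atoms: hydrogen peroxide OO
Why: Acid-catalysed Dakin oxidation as in step 1; the migrating aryl carbon again has an ortho and a para methoxy group, and formate 11 is methanolysed in the flask.

Step 7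
Reactants: 12 2,3,4,5-tetramethoxyphenol
Product: 13 2,3,4,4,5-pentamethoxycyclohexa-2,5-dien-1-one
Conditions: PhI(OAc)2 (1.1 equiv), MeOH, 0 °C; NaHCO3 quench
Reagents that add atoms: methanol CO
Why: Oxidative dearomatisation of a para-methoxyphenol with a trivalent iodine reagent; the phenol exchanges onto iodine, methanol adds at the para carbon where the positive charge is stabilised by the methoxy group, and iodobenzene leaves, which is the normal course for 4-methoxyphenols; 13 is acid-labile and is used without delay.

Step 8
Reactants: 7 6,7,8-trimethoxy-2H-chromene; 13 2,3,4,4,5-pentamethoxycyclohexa-2,5-dien-1-one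
Product: 14 (6aS,11aS)-2,3,4,7,8,9,10-heptamethoxy-6a,11a-dihydro-6H-[1]benzofuro[3,2-c]chromene (cis-fused)
Conditions: 3,3'-bis(2,4,6-triisopropylphenyl)-1,1'-binaphthyl-2,2'-diyl N-triflylphosphoramide (10 mol%, the antipode that furnishes (6aS,11aS)-14), 5 Å MS, CH2Cl2, −40 °C, slow addition of 13; Et3N quench
Reagents that add atoms: none
Why: Proposed new method: the closest known reactions are the acid-promoted formal [3+2] annulations of quinone monoketals with styrenes and 2H-chromenes, which are racemic, and chiral-anion catalysis of oxocarbenium ions by confined phosphoramide acids; the two have not been combined on a phenoxonium ion. The acid protonates a ketal oxygen of 13 and, with loss of methanol to the sieves, gives the 2,3,4,5-tetramethoxyphenoxonium ion as a contact ion pair with the chiral phosphoramide anion. C3 of 7 attacks C6 of the cation, its only C–H carbon and a terminus of the allyl cation C4–C5–C6, because the cation that results at C4 of the chromene is stabilised by O1 and the 7-methoxy group. The former carbonyl oxygen then captures this benzylic cation in a 5-exo-trig closure (the C4–C4a π-bond of the cation lies outside the new ring), and loss of the C6 proton aromatises ring B and returns the acid. C6a is set in the C–C bond-forming step: the anion covers one face of the planar cation and, in the stacked approach that closure requires, decides which enantiotopic face of the C3=C4 bond is presented. C11a follows from C6a because the dihydrofuran fused to the pyran ring closes cis (the trans-fused ring is highly strained), and this centre is erased in step 9 in any case. Regioselectivity comes from the substrate, since attack at the fully substituted carbons C2 and C4 of the cation is hindered and cannot give an aromatic product; the enol-ether-like alkene is more nucleophilic than the hindered C5–H of ring A; only the absolute sense rests on the catalyst.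

Step 9
Reactants: 14 (6aS,11aS)-2,3,4,7,8,9,10-heptamethoxy-6a,11a-dihydro-6H-[1]benzofuro[3,2-c]chromene
Product: 15 2,3,4,5-tetramethoxy-6-[(3S)-6,7,8-trimethoxy-3,4-dihydro-2H-chromen-3-yl]phenol
Conditions: H2 (1 atm), 10% Pd/C, EtOAc–AcOH, rt
Reagents that add atoms: none
Why: Catalytic hydrogenolysis of the benzylic C11a–O11 aryl ether bond, the classical conversion of pterocarpans into 2'-hydroxyisoflavans; only this C–O bond is benzylic, C6a is not part of the bond that breaks and keeps its configuration (now C3, S), and the methyl ethers and the O5–C6 ether are not cleaved.

Step 10
Reactants: 15 2,3,4,5-tetramethoxy-6-[(3S)-6,7,8-trimethoxy-3,4-dihydro-2H-chromen-3-yl]phenol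
Product: 16 2,3,5-trimethoxy-6-[(3S)-6,7,8-trimethoxy-3,4-dihydro-2H-chromen-3-yl]cyclohexa-2,5-diene-1,4-dione
Conditions: PhI(OAc)2 (1.1 equiv), MeCN–H2O, 0 °C
Reagents that add atoms: water O
Why: Oxidative demethylation of a para-methoxyphenol to a para-quinone with a trivalent iodine reagent; the phenol, the only free hydroxyl group, binds to iodine, water adds at C3' para to it, and the hemiketal loses methanol; ring A has no free phenol and should not react, and the weakly acidic medium avoids base-induced tautomerisation at C3.

## Compound list

1 | 2,3,4-trimethoxybenzaldehyde | COc1ccc(C=O)c(OC)c1OC | starting material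
2 | 2,3,4-trimethoxyphenyl formate | COc1ccc(OC=O)c(OC)c1OC | intermediate (not isolated)
3 | 2,3,4-trimethoxyphenol | COc1ccc(O)c(OC)c1OC | intermediate
4 | propargyl bromide (3-bromoprop-1-yne) | C#CCBr | starting material
5 | 1,2,3-trimethoxy-4-(prop-2-yn-1-yloxy)benzene | COc1ccc(OCC#C)c(OC)c1OC | intermediate
6 | 6-(propa-1,2-dienyl)-2,3,4-trimethoxyphenol | COc1cc(C=C=C)c(O)c(OC)c1OC | intermediate (not isolated)
7 | 6,7,8-trimethoxy-2H-chromene | COc1cc2C=CCOc2c(OC)c1OC | intermediate
8 | 1,2,3,4-tetramethoxybenzene | COc1ccc(OC)c(OC)c1OC | intermediate
9 | N,N-dimethyl-2,3,4,5-tetramethoxybenzylideneiminium chloride | COc1cc(C=[N+](C)C)c(OC)c(OC)c1OC.[Cl-] | intermediate (not isolated)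
10 | 2,3,4,5-tetramethoxybenzaldehyde | COc1cc(C=O)c(OC)c(OC)c1OC | intermediate
11 | 2,3,4,5-tetramethoxyphenyl formate | COc1cc(OC=O)c(OC)c(OC)c1OC | intermediate (not isolated)
12 | 2,3,4,5-tetramethoxyphenol | COc1cc(O)c(OC)c(OC)c1OC | intermediate
13 | 2,3,4,4,5-pentamethoxycyclohexa-2,5-dien-1-one | O=C1C=C(OC)C(OC)(OC)C(OC)=C1OC | intermediate
14 | (6aS,11aS)-2,3,4,7,8,9,10-heptamethoxy-6a,11a-dihydro-6H-[1]benzofuro[3,2-c]chromene | COc1c(OC)c(OC)c(OC)c2c1[C@H]1COc3c(cc(OC)c(OC)c3OC)[C@H]1O2 | intermediate
15 | 2,3,4,5-tetramethoxy-6-[(3S)-6,7,8-trimethoxy-3,4-dihydro-2H-chromen-3-yl]phenol | COc1c(OC)c(OC)c(OC)c(O)c1[C@H]1COc2c(cc(OC)c(OC)c2OC)C1 | intermediate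
16 | 2,3,5-trimethoxy-6-[(3S)-6,7,8-trimethoxy-3,4-dihydro-2H-chromen-3-yl]cyclohexa-2,5-diene-1,4-dione | COC1=C(OC)C(=O)C([C@H]2COc3c(cc(OC)c(OC)c3OC)C2)=C(OC)C1=O | target

## Step count and least certain steps

Total: 10 steps. Longest linear sequence: 8 steps (steps 1, 4, 5, 6, 7, 8, 9 and 10); the chromene branch (steps 1, 2 and 3) joins at step 8.

Step 8 (key step). The most likely failure is poor facial selectivity: neither the phenoxonium ion nor the chromene has a hydrogen-bond donor to anchor the anion, so the induction depends on ion pairing alone. Further risks are acid-induced oligomerisation of 7, hydrolysis of 13 to the quinone by traces of water, capture of the C4 cation by the released methanol or by a ring carbon (bridged adducts), and re-ionisation of 14 followed by loss of H6a, which would erode the enantiomeric purity. More confined acids of the imidodiphosphorimidate type would be tried first. The fallback uses known chemistry; it sets out from 13 and 7 and comes back at 14. Hydrolysis of 13 (dilute aqueous acid, THF) gives 2,3,5-trimethoxycyclohexa-2,5-diene-1,4-dione F1. F1 and 7 are combined in CH2Cl2 at −78 °C with a stoichiometric amount of TiCl2(TADDOLate), made from TiCl4, Ti(OiPr)4 and the TADDOL antipode that leads to the (6aS,11aS) series; this is the known enantioselective annulation of 2-alkoxybenzoquinones with 2H-chromenes. Tetravalent titanium bound to the C4 carbonyl and a flanking methoxy group activates C6, the only C–H carbon of F1; C3 of 7 adds there and the C1 carbonyl oxygen closes the dihydrofuran, giving (6aS,11aS)-2,3,4,7,9,10-hexamethoxy-6a,11a-dihydro-6H-[1]benzofuro[3,2-c]chromen-8-ol F2. O-Methylation of F2 (MeI, K2CO3, acetone) gives 14, and crystallisation can raise its enantiomeric purity.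

Step 3. Thermal stress is the risk: the electron-rich chromene can polymerise or decompose at the temperature of the rearrangement, and allenylphenol 6 can close to a 2-methylbenzofuran instead. The fallback sets out from 3 and comes back at 7. Magnesium-mediated ortho-formylation (MgCl2, Et3N, paraformaldehyde, MeCN, reflux) at the only free ortho position gives 2-hydroxy-3,4,5-trimethoxybenzaldehyde F3. Its phenoxide reacts with vinyltriphenylphosphonium bromide (K2CO3, DMF) by oxa-Michael addition and intramolecular Wittig reaction to give 7. Step 2 and compound 5 then fall away.

Step 9. Sluggish cleavage of the crowded benzylic C–O bond on the catalyst surface is the most likely problem. The fallback sets out from 14 and comes back at 15 and makes no new compound (F0). It is an ionic hydrogenation (Et3SiH, BF3·OEt2, CH2Cl2, −78 to −40 °C): the Lewis acid ionises the C11a–O11 bond to the cation stabilised by O1 and the 7-methoxy group, and the silane delivers hydride to C4. Low temperature and excess silane are needed so that hydride capture outruns loss of H3, which would racemise the centre.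

Step 10. Water may add ortho instead of para to the iodine-bound phenol (ortho-quinone formation), ring A may be oxidised by excess reagent, and the product can racemise through its quinone methide tautomer if exposed to base. The fallback sets out from 15 and comes back at 16 in two stages. Oxidation with PhI(OAc)2 in anhydrous MeOH at 0 °C, the reaction type of step 7 on the same substitution pattern, gives the isolable ketal 2,3,4,4,5-pentamethoxy-6-[(3S)-6,7,8-trimethoxy-3,4-dihydro-2H-chromen-3-yl]cyclohexa-2,5-dien-1-one F4. Mild hydrolysis of F4 (aqueous oxalic acid, THF) then gives 16 with no choice of regiochemistry left.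

## Further compounds

F1 | step 8 | 2,3,5-trimethoxycyclohexa-2,5-diene-1,4-dione | COC1=CC(=O)C(OC)=C(OC)C1=O
F2 | step 8 | (6aS,11aS)-2,3,4,7,9,10-hexamethoxy-6a,11a-dihydro-6H-[1]benzofuro[3,2-c]chromen-8-ol | COc1c(O)c(OC)c(OC)c2c1[C@H]1COc3c(cc(OC)c(OC)c3OC)[C@H]1O2
F3 | step 3 | 2-hydroxy-3,4,5-trimethoxybenzaldehyde | COc1cc(C=O)c(O)c(OC)c1OC
F0 | step 9 | none | none
F4 | step 10 | 2,3,4,4,5-pentamethoxy-6-[(3S)-6,7,8-trimethoxy-3,4-dihydro-2H-chromen-3-yl]cyclohexa-2,5-dien-1-one | COC1=C(OC)C(=O)C([C@H]2COc3c(cc(OC)c(OC)c3OC)C2)=C(OC)C1(OC)OC
A1 | alternative 1 | dimethyl squarate (3,4-dimethoxycyclobut-3-ene-1,2-dione) | COC1=C(OC)C(=O)C1=O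
A2 | alternative 1 | 4-[(4S)-5-(tert-butyldimethylsilyloxy)-4-(pentamethoxyphenyl)pent-1-yn-1-yl]-4-hydroxy-2,3-dimethoxycyclobut-2-en-1-one (carbinol carbon unassigned) | COc1c(OC)c(OC)c(OC)c(OC)c1[C@H](CC#CC1(O)C(OC)=C(OC)C1=O)CO[Si](C)(C)C(C)(C)C
A3 | alternative 1 | 5-[(2S)-3-(tert-butyldimethylsilyloxy)-2-(pentamethoxyphenyl)propyl]-2,3-dimethoxy-1,4-benzoquinone | COc1c(OC)c(OC)c(OC)c(OC)c1[C@H](CC2=CC(=O)C(OC)=C(OC)C2=O)CO[Si](C)(C)C(C)(C)C
A4 | alternative 2 | (1R,2S)-5,6,7-trimethoxy-2-(pentamethoxyphenyl)-2,3-dihydro-1H-inden-1-ol (cis) | COc1c(OC)c(OC)c(OC)c(OC)c1[C@H]1[C@@H](O)c2c(OC)c(OC)c(OC)cc2C1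
A5 | alternative 2 | (3S)-6,7,8-trimethoxy-3-(pentamethoxyphenyl)chroman-2-ol (anomeric mixture) | COc1c(OC)c(OC)c(OC)c(OC)c1[C@H]1C(O)Oc2c(cc(OC)c(OC)c2OC)C1
A6 | alternative 3 | 2,3,4-trimethoxycyclobut-2-en-1-one | COC1C(OC)=C(OC)C1=O
A7 | alternative 3 | triisopropyl({[(3S)-6,7,8-trimethoxy-3,4-dihydro-2H-chromen-3-yl]ethynyl}oxy)silane | CC(C)[Si](OC#C[C@H]1COc2c(cc(OC)c(OC)c2OC)C1)(C(C)C)C(C)C
A8 | alternative 3 | 4,5,6-trimethoxy-2-[(3S)-6,7,8-trimethoxychroman-3-yl]-3-(triisopropylsilyloxy)phenol | Oc1c(OC)c(OC)c(OC)c(O[Si](C(C)C)(C(C)C)C(C)C)c1[C@H]1COc2c(cc(OC)c(OC)c2OC)C1
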